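**Retrosynthetic overview**
1. The C3–O–C16 oxepane is closed last, from the C3 (tertiary) / C16 (primary) diol 32 via the primary triflate.
2. The tetrahydrofuran (and with it the oxonane) comes from a transannular 5-exo opening of a 2,3-epoxide by the C9 hydroxyl inside a cis-fused 6/10 carbocycle. That carbocycle is closed at C8–C9 by a Cr-mediated allylation in the same flask (28 → 29 → 30).
3. Epoxy alcohol 26 comes from threo-selective, hydroxyl-directed epoxidation of a (Z)-allylic alcohol, itself made by a boron aldol (C4–C5) of Z-enal 23 with chloromethyl enone 14.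
4. The cyclohexane comes from a catalytic asymmetric endo Diels–Alder of the Roche-ester enal 5 with dienyl ether 10 (sets C1, C10, C14; C15 from the chiral pool; the C12 methyl comes with the diene). C11/C12 follow by hydroboration–oxidation and reduction.
5. Ring order: cyclohexane → ten-membered carbocycle → tetrahydrofuran/oxonane → oxepane.

Assumption: locants C1–C20 are asbestinane numbering of the given SMILES (C2–O–C9 THF, C3–O–C16 oxepane, C4 octanoate, C6 ketone, C7=C19, C11 acetate, C12 methyl); the antipodes quoted for the imidazolidinone (step 9) and Ipc2BCl (step 15) are those predicted by the usual facial models, and the enantiomeric reagent is used if the sense proves opposite.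

**Route**

Step 1
Reactants: 1 methyl (2S)-3-hydroxy-2-methylpropanoate
Product: 2 methyl (2S)-3-[(tert-butyldiphenylsilyl)oxy]-2-methylpropanoate
Conditions: TBDPSCl, imidazole, DMF, rt
Reagents that add atoms: tert-butyl(chloro)diphenylsilane, CC(C)(C)[Si](Cl)(c1ccccc1)c1ccccc1
Why: Standard silylation of the primary alcohol; the stereocentre (future C15) is not touched.

Step 2
Reactants: 2 methyl (2S)-3-[(tert-butyldiphenylsilyl)oxy]-2-methylpropanoate
Product: 3 (2S)-3-[(tert-butyldiphenylsilyl)oxy]-2-methylpropanal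
Conditions: DIBAL (1.1 equiv), CH2Cl2, −78 °C; Rochelle salt
Reagents that add atoms: none
Why: Partial ester reduction; the tetrahedral aluminate is stable at −78 °C and collapses to the aldehyde on work-up without α-epimerisation.

Step 3
Reactants: 3 (2S)-3-[(tert-butyldiphenylsilyl)oxy]-2-methylpropanal; 4 (triphenylphosphoranylidene)acetaldehyde
Product: 5 (2E,4R)-5-[(tert-butyldiphenylsilyl)oxy]-4-methylpent-2-enal
Conditions: PhMe, 80 °C
Reagents that add atoms: none
Why: Wittig reaction of a stabilised ylide gives the E-enal; the α-stereocentre is kept under these neutral conditions.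

Step 4
Reactants: 6 methacrolein; 7 triethyl phosphonoacetate
Product: 8 ethyl (2E)-4-methylpenta-2,4-dienoate
Conditions: NaH, THF, 0 °C → rt
Reagents that add atoms: none
Why: Horner–Wadsworth–Emmons olefination, E-selective.

Step 5
Reactants: 8 ethyl (2E)-4-methylpenta-2,4-dienoate
Product: 9 (2E)-4-methylpenta-2,4-dien-1-ol
Conditions: DIBAL (2.2 equiv), CH2Cl2, −78 → 0 °C
Reagents that add atoms: none
Why: 1,2-Reduction of the conjugated ester to the allylic alcohol.

Step 6
Reactants: 9 (2E)-4-methylpenta-2,4-dien-1-ol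
Product: 10 1-methoxy-4-({[(2E)-4-methylpenta-2,4-dien-1-yl]oxy}methyl)benzene
Conditions: NaH, PMBCl, TBAI (cat.), THF/DMF, 0 °C → rt
Reagents that add atoms: 4-methoxybenzyl chloride, COc1ccc(CCl)cc1
Why: Williamson etherification; PMB survives the acidic aqueous Diels–Alder conditions and is removed oxidatively later.

Step 7
Reactants: 11 but-3-en-2-one; 12 formaldehyde
Product: 13 3-(hydroxymethyl)but-3-en-2-one
Conditions: aq. HCHO, DABCO (cat.), THF/H2O, rt
Reagents that add atoms: none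
Why: Morita–Baylis–Hillman reaction of the vinyl ketone with formaldehyde.

Step 8
Reactants: 13 3-(hydroxymethyl)but-3-en-2-one
Product: 14 3-(chloromethyl)but-3-en-2-one
Conditions: SOCl2, Et2O, 0 °C → rt
Reagents that add atoms: thionyl chloride, O=S(Cl)Cl
Why: Chlorination through the chlorosulfite; SN2 and SN2′ give the same product because the two CH2 termini are equivalent.

Step 9
Reactants: 10 1-methoxy-4-({[(2E)-4-methylpenta-2,4-dien-1-yl]oxy}methyl)benzene; 5 (2E,4R)-5-[(tert-butyldiphenylsilyl)oxy]-4-methylpent-2-enal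
Product: 15 (1S,2R,6S)-6-[(2R)-1-(TBDPS-oxy)propan-2-yl]-2-[(4-methoxybenzyloxy)methyl]-4-methylcyclohex-3-ene-1-carbaldehyde (C1 S, C10 R, C14 S, C15 R)
Conditions: (2R,5R)-5-benzyl-2,2,3-trimethylimidazolidin-4-one·HClO4 (20 mol %), MeCN/H2O 95:5, −10 °C → rt
Reagents that add atoms: none
Why: Iminium-catalysed (MacMillan) Diels–Alder: the 1-substituted-3-methyl diene gives the "ortho/para" regioisomer (C1–C10 and C13–C14 bonds), the E-enal fixes C1/C14 trans, endo addition fixes C1/C10 cis, and the catalyst blocks the Cα-Si face so the diene adds to Cα-Re (1S); C15 comes from the Roche ester.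

Step 10
Reactants: 15 Diels–Alder aldehyde; 16 ethyl 2-[bis(2,2,2-trifluoroethoxy)phosphoryl]propanoate
Product: 17 ethyl (2Z)-2-methyl-3-(cyclohexenyl)prop-2-enoate (15 with CHO replaced by (Z)-CH=C(CH3)CO2Et; C2=C3 Z, C4 = ester carbon)
Conditions: KHMDS, 18-crown-6, THF, −78 °C
Reagents that add atoms: none
Why: Still–Gennari olefination gives the Z-trisubstituted enoate (C1 cis to C4) at −78 °C without epimerising C1.

Step 11
Reactants: 17 Z-enoate
Product: 19 C11 ketone (12R, C12–CH3 cis to the C10 CH2OPMB group; Z-enoate intact), via C11 alkylborane 18 (not isolated)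
Conditions: BH3·THF (1.0 equiv), THF, 0 °C; then NMO, TPAP (5 mol %), 4 Å MS, CH2Cl2, rt
Reagents that add atoms: N-methylmorpholine N-oxide, C[N+]1([O-])CCOCC1 (carbonyl O); borane–THF, B.C1CCOC1 (its boron is in 18 only)
Why: Hydroboration of the electron-rich ring alkene (the conjugated ester is much slower) puts boron on C11 and hydrogen on C12 from the face anti to the adjacent pseudoaxial C10 substituent, so the C12 methyl ends cis to C10–CH2OPMB; amine-oxide/TPAP oxidation of the organoborane then gives the ketone under non-epimerising conditions.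

Step 12
Reactants: 19 C11 ketone
Product: 21 diol: (11R)-alcohol and (Z)-allylic primary alcohol at C4, via (11R)-hydroxy ester 20 (not isolated)
Conditions: L-Selectride (1.1 equiv), THF, −78 °C; then DIBAL (3.5 equiv), −78 → −20 °C; Rochelle salt
Reagents that add atoms: none
Why: The bulky hydride attacks the ketone equatorially, from the face opposite the C10 and C12 substituents, giving the axial 11-OH cis to both (as in the target); DIBAL then reduces the enoate 1,2 to the allylic alcohol with Z retained.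

Step 13
Reactants: 21 diol
Product: 22 (2Z)-enal (C4 aldehyde) with free 11-OH
Conditions: MnO2, CH2Cl2, rt
Reagents that add atoms: none
Why: MnO2 oxidises only the allylic primary alcohol; neutral conditions keep the Z geometry.

Step 14
Reactants: 22 hydroxy Z-enal
Product: 23 11-O-acetyl Z-enal
Conditions: Ac2O, pyridine, DMAP (cat.), CH2Cl2, 0 °C
Reagents that add atoms: acetic anhydride, CC(=O)OC(C)=O
Why: Acylation of the only free hydroxyl; the acetate is the one in the target and every later step is chosen to tolerate it.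

Step 15
Reactants: 14 3-(chloromethyl)but-3-en-2-one; 23 11-O-acetyl Z-enal
Product: 25 (4R)-aldol: C4–OH, C6 ketone, C7=C19H2, C8H2Cl, 2Z-alkene, via enol diisopinocampheylborinate 24 (not isolated)
Conditions: 14, (−)-Ipc2BCl, i-Pr2NEt, Et2O, −78 °C; then 23, −78 → −20 °C; H2O2, pH 7 buffer, MeOH
Reagents that add atoms: (−)-B-chlorodiisopinocampheylborane, ClB([C@@H]1C[C@@H]2C[C@@H](C2(C)C)[C@H]1C)[C@@H]1C[C@@H]2C[C@@H](C2(C)C)[C@H]1C (its B(Ipc)2 unit is in 24 only)
Why: Paterson boron aldol of a methyl ketone: only the methyl group can enolise, the hindered amine does not displace the allylic chloride at −78 °C, and the Ipc ligands direct C5 to the Re face of the enal (4R, reagent control).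

Step 16
Reactants: 25 (4R)-aldol
Product: 26 (2R,3S,4R)-2,3-epoxy-4-ol (cis epoxide, threo to the 4-OH)
Conditions: mCPBA, CH2Cl2, 0 °C
Reagents that add atoms: 3-chloroperoxybenzoic acid, O=C(OO)c1cccc(Cl)c1
Why: Hydroxyl-directed (Henbest) epoxidation: A(1,3) strain with the cis C1 substituent holds H4 in the alkene plane, so oxygen is delivered to the OH face and the threo epoxide results; the enone C7=C19 is inert to the peracid.

Step 17
Reactants: 26 epoxy alcohol
Product: 28 C9 aldehyde (epoxy alcohol, allylic chloride and enone intact), via C9 primary alcohol 27 (not isolated)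
Conditions: DDQ, CH2Cl2/pH 7 buffer, 0 °C; then PhI(OAc)2, TEMPO (cat.), rt
Reagents that add atoms: none
Why: Oxidative PMB cleavage, then oxoammonium (TEMPO) oxidation, which takes the primary C9 alcohol and leaves the secondary 4-OH; neutral conditions protect C10 and the epoxide.

Step 18
Reactants: 28 C9 aldehyde
Product: 30 tricyclic diol (C2–O–C9 tetrahydrofuran in a nine-membered oxonane, cis-fused cyclohexane; 2S,3S,4R,9S; 3-OH, 4-OH, C6 ketone, C7=C19H2), via ten-membered carbocyclic (9S)-alcohol 29 (not isolated)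
Conditions: CrCl2 (8 equiv), THF/DMF, 2 mM (slow addition), rt; then Ti(Oi-Pr)4 (2 equiv), 40 °C
Reagents that add atoms: none
Why: Proposed new method: CrCl2 turns the 2-acylallyl chloride into an allylchromium(III) that adds to the C9 aldehyde (closest known type: macrocyclic Nozaki–Hiyama allylation to 10- and 14-membered carbocycles), with C8 delivered anti to the C10–C11 bond and past H10 (Felkin–Anh, the tether can only approach gauche to C1) to give the 9S alkoxide, which then opens the Ti-chelated 2,3-epoxy-4-ol transannularly by 5-exo attack at C2, the carbon distal to the carbinol (closest known type: Ti(Oi-Pr)4-directed opening of 2,3-epoxy alcohols), with inversion at C2 and retention at C3.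

Step 19
Reactants: 30 tricyclic diol
Product: 31 4-O-octanoate (3-OH free)
Conditions: n-C7H15COCl, pyridine, DMAP (cat.), CH2Cl2, −20 → 0 °C
Reagents that add atoms: octanoyl chloride, CCCCCCCC(=O)Cl
Why: Acylation of the secondary 4-OH; the tertiary 3-OH does not react and the low temperature avoids β-elimination of the new β-acyloxy ketone.

Step 20
Reactants: 31 4-O-octanoate
Product: 32 C16 primary alcohol (C3/C16 diol)
Conditions: HF·pyridine, pyridine/THF, 0 °C → rt
Reagents that add atoms: none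
Why: Fluoride cleavage of the primary TBDPS ether under buffered, non-basic conditions that spare both esters and the enone.

Step 21
Reactants: 32 C3/C16 diol
Product: 34 Asbestinin 16, via C16 triflate 33 (not isolated)
Conditions: Tf2O (1.1 equiv), 2,6-lutidine, CH2Cl2, −78 → 0 °C
Reagents that add atoms: trifluoromethanesulfonic anhydride, O=S(=O)(OS(=O)(=O)C(F)(F)F)C(F)(F)F (its Tf group is in 33 only)
Why: The primary alcohol is triflated selectively and the tertiary 3-OH displaces the triflate (7-exo-tet Williamson-type etherification); no bond to a stereocentre is broken.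

**Compound list**
1 | methyl (2S)-3-hydroxy-2-methylpropanoate (Roche ester) | C[C@@H](CO)C(=O)OC | starting material
2 | methyl (2S)-3-[(tert-butyldiphenylsilyl)oxy]-2-methylpropanoate | COC(=O)[C@@H](C)CO[Si](c1ccccc1)(c1ccccc1)C(C)(C)C | intermediate
3 | (2S)-3-[(tert-butyldiphenylsilyl)oxy]-2-methylpropanal | O=C[C@@H](C)CO[Si](c1ccccc1)(c1ccccc1)C(C)(C)C | intermediate
4 | (triphenylphosphoranylidene)acetaldehyde | O=CC=P(c1ccccc1)(c1ccccc1)c1ccccc1 | starting material
5 | (2E,4R)-5-[(tert-butyldiphenylsilyl)oxy]-4-methylpent-2-enal | O=C/C=C/[C@@H](C)CO[Si](c1ccccc1)(c1ccccc1)C(C)(C)C | intermediate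
6 | methacrolein | C=C(C)C=O | starting material
7 | triethyl phosphonoacetate | CCOC(=O)CP(=O)(OCC)OCC | starting material
8 | ethyl (2E)-4-methylpenta-2,4-dienoate | C=C(C)/C=C/C(=O)OCC | intermediate
9 | (2E)-4-methylpenta-2,4-dien-1-ol | C=C(C)/C=C/CO | intermediate
10 | 1-methoxy-4-({[(2E)-4-methylpenta-2,4-dien-1-yl]oxy}methyl)benzene | C=C(C)/C=C/COCc1ccc(OC)cc1 | intermediate
11 | but-3-en-2-one | C=CC(C)=O | starting material
12 | formaldehyde | C=O | starting material
13 | 3-(hydroxymethyl)but-3-en-2-one | CC(=O)C(=C)CO | intermediate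
14 | 3-(chloromethyl)but-3-en-2-one | CC(=O)C(=C)CCl | intermediate
15 | Diels–Alder aldehyde: cyclohex-3-ene-1-carbaldehyde with C10–CH2OPMB cis and C14–CH(CH3)CH2OTBDPS trans to CHO, C12 methyl on the alkene (1S,10R,14S,15R) | O=C[C@H]1[C@@H](CC(C)=C[C@H]1COCc1ccc(OC)cc1)[C@@H](C)CO[Si](c1ccccc1)(c1ccccc1)C(C)(C)C | intermediate
16 | ethyl 2-[bis(2,2,2-trifluoroethoxy)phosphoryl]propanoate | CCOC(=O)C(C)P(=O)(OCC(F)(F)F)OCC(F)(F)F | starting material
17 | (2Z)-enoate: 15 with CHO replaced by (Z)-CH=C(CH3)CO2Et | CCOC(=O)/C(C)=C\[C@H]1[C@@H](CC(C)=C[C@H]1COCc1ccc(OC)cc1)[C@@H](C)CO[Si](c1ccccc1)(c1ccccc1)C(C)(C)C | intermediate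
18 | C11 alkylborane (BH2 trans to the C10 substituent, C12 methyl cis to it) | CCOC(=O)/C(C)=C\[C@H]1[C@@H](C[C@@H](C)[C@H](B)[C@H]1COCc1ccc(OC)cc1)[C@@H](C)CO[Si](c1ccccc1)(c1ccccc1)C(C)(C)C | intermediate
19 | C11 ketone (12R), Z-enoate | CCOC(=O)/C(C)=C\[C@H]1[C@@H](C[C@@H](C)C(=O)[C@H]1COCc1ccc(OC)cc1)[C@@H](C)CO[Si](c1ccccc1)(c1ccccc1)C(C)(C)C | intermediate
20 | (11R)-hydroxy Z-enoate (11-OH cis to C10 and C12 substituents) | CCOC(=O)/C(C)=C\[C@H]1[C@@H](C[C@@H](C)[C@@H](O)[C@H]1COCc1ccc(OC)cc1)[C@@H](C)CO[Si](c1ccccc1)(c1ccccc1)C(C)(C)C | intermediate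
21 | diol: (Z)-allylic alcohol (C4H2OH) and 11-OH | OC/C(C)=C\[C@H]1[C@@H](C[C@@H](C)[C@@H](O)[C@H]1COCc1ccc(OC)cc1)[C@@H](C)CO[Si](c1ccccc1)(c1ccccc1)C(C)(C)C | intermediate
22 | (2Z)-enal with free 11-OH | O=C/C(C)=C\[C@H]1[C@@H](C[C@@H](C)[C@@H](O)[C@H]1COCc1ccc(OC)cc1)[C@@H](C)CO[Si](c1ccccc1)(c1ccccc1)C(C)(C)C | intermediate
23 | 11-O-acetyl (2Z)-enal | O=C/C(C)=C\[C@H]1[C@@H](C[C@@H](C)[C@@H](OC(C)=O)[C@H]1COCc1ccc(OC)cc1)[C@@H](C)CO[Si](c1ccccc1)(c1ccccc1)C(C)(C)C | intermediate
24 | enol diisopinocampheylborinate of 14 | C=C(OB([C@@H]1C[C@@H]2C[C@@H](C2(C)C)[C@H]1C)[C@@H]1C[C@@H]2C[C@@H](C2(C)C)[C@H]1C)C(=C)CCl | intermediate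
25 | (4R)-aldol: 4-OH, C6 ketone, C7=C19H2, C8H2Cl, 2Z | ClCC(=C)C(=O)C[C@@H](O)/C(C)=C\[C@H]1[C@@H](C[C@@H](C)[C@@H](OC(C)=O)[C@H]1COCc1ccc(OC)cc1)[C@@H](C)CO[Si](c1ccccc1)(c1ccccc1)C(C)(C)C | intermediate
26 | (2R,3S,4R)-2,3-epoxy-4-ol | ClCC(=C)C(=O)C[C@@H](O)[C@]1(C)O[C@@H]1[C@H]2[C@@H](C[C@@H](C)[C@@H](OC(C)=O)[C@H]2COCc3ccc(OC)cc3)[C@@H](C)CO[Si](c3ccccc3)(c3ccccc3)C(C)(C)C | intermediate
27 | 26 with free C9H2OH | ClCC(=C)C(=O)C[C@@H](O)[C@]1(C)O[C@@H]1[C@H]2[C@@H](C[C@@H](C)[C@@H](OC(C)=O)[C@H]2CO)[C@@H](C)CO[Si](c3ccccc3)(c3ccccc3)C(C)(C)C | intermediate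
28 | C9 aldehyde | ClCC(=C)C(=O)C[C@@H](O)[C@]1(C)O[C@@H]1[C@H]2[C@@H](C[C@@H](C)[C@@H](OC(C)=O)[C@H]2C=O)[C@@H](C)CO[Si](c3ccccc3)(c3ccccc3)C(C)(C)C | intermediate
29 | ten-membered carbocycle cis-fused to the cyclohexane: (9S)-9-OH, 2,3-epoxide, 4-OH, C6 ketone, C7=C19H2 | C=C1C[C@H](O)[C@@H]2[C@H](OC(C)=O)[C@H](C)C[C@@H]([C@@H](C)CO[Si](c3ccccc3)(c3ccccc3)C(C)(C)C)[C@@H]2[C@H]2O[C@@]2(C)[C@H](O)CC1=O | intermediate
30 | tricyclic diol: C2–O–C9 tetrahydrofuran/oxonane, (2S,3S,4R,9S), 3-OH, 4-OH, 16-OTBDPS | C=C1C[C@@H]2O[C@@H]([C@H]3[C@@H](C[C@@H](C)[C@@H](OC(C)=O)[C@H]32)[C@@H](C)CO[Si](c2ccccc2)(c2ccccc2)C(C)(C)C)[C@](O)(C)[C@H](O)CC1=O | intermediate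
31 | 30 4-O-octanoate | C=C1C[C@@H]2O[C@@H]([C@H]3[C@@H](C[C@@H](C)[C@@H](OC(C)=O)[C@H]32)[C@@H](C)CO[Si](c2ccccc2)(c2ccccc2)C(C)(C)C)[C@](O)(C)[C@H](OC(=O)CCCCCCC)CC1=O | intermediate
32 | C3/C16 diol (16-OH free) | C=C1C[C@@H]2O[C@@H]([C@H]3[C@@H](C[C@@H](C)[C@@H](OC(C)=O)[C@H]32)[C@@H](C)CO)[C@](O)(C)[C@H](OC(=O)CCCCCCC)CC1=O | intermediate
33 | C16 triflate of 32 | C=C1C[C@@H]2O[C@@H]([C@H]3[C@@H](C[C@@H](C)[C@@H](OC(C)=O)[C@H]32)[C@@H](C)COS(=O)(=O)C(F)(F)F)[C@](O)(C)[C@H](OC(=O)CCCCCCC)CC1=O | intermediate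
34 | Asbestinin 16 | C=C1C[C@@H]2O[C@H]3[C@H]4[C@@H](C[C@@H](C)[C@@H](OC(C)=O)[C@H]42)[C@@H](C)CO[C@@]3(C)[C@H](OC(=O)CCCCCCC)CC1=O | target

**Step count and risks**

Total steps: 21. Longest linear sequence: 16 (steps 1–3, then 9–21).

The three steps most likely to fail:

Step 18. The ten-membered ring closure, the C9 configuration and the regiochemistry of the transannular opening are all decided in one flask, and none has a direct precedent on this substrate. The fallback moves the epoxidation to after the ring closure. It sets out from 25: DDQ then PhI(OAc)2/TEMPO give the alkene aldehyde F1; CrCl2 in THF/DMF at high dilution closes the ring to the macrocyclic (2Z)-cyclodecene diol F2, which is isolated so that its C9 epimer can be removed; VO(acac)2/t-BuOOH then epoxidises C2=C3 from the ring periphery under direction of the allylic 4-OH, and the C9 hydroxyl opens the epoxide in the same flask. The route is rejoined at 30.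

Step 15. Enone 14 carries an allylic chloride and may not survive enolisation with an amine base; the facial control of the Ipc reagent on this hindered Z-enal is also untested. The fallback masks the chloride as a silyl ether and installs it after the aldol. It sets out from 23 (and 13): TBSCl/imidazole on 13 gives 3-{[tert-butyl(dimethyl)silyl]oxymethyl}but-3-en-2-one F3; the same Ipc2BCl aldol with 23 gives the silyl-protected aldol F4; HF·pyridine removes the primary allylic TBS group (TBDPS and PMB stay) to give the C8 allylic alcohol F5; MsCl, 2,4,6-collidine and LiCl in DMF convert only the allylic primary alcohol into the chloride. The route is rejoined at 25.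

Step 9. A β-branched enal with an acyclic diene is at the edge of iminium catalysis, and endo and facial selectivity may both be moderate. The fallback uses auxiliary control with a strong Lewis acid. It sets out from 3 (and 10): Horner–Wadsworth–Emmons reaction of 3 with diethyl {2-[(4R)-4-benzyl-2-oxo-1,3-oxazolidin-3-yl]-2-oxoethyl}phosphonate (LiCl, i-Pr2NEt) gives the (E)-enoyl oxazolidinone F6; Et2AlCl-promoted Diels–Alder with 10 at −78 °C (diene anti to the benzyl group of the chelated s-cis imide, endo) gives the adduct imide F7; LiBH4 removes the auxiliary to give the primary alcohol F8; Dess–Martin oxidation follows. The route is rejoined at 15.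

Further compounds
F1 | step 18 | alkene aldehyde: 25 with the C9 CH2OPMB converted to CHO | ClCC(=C)C(=O)C[C@@H](O)/C(C)=C\[C@H]1[C@@H](C[C@@H](C)[C@@H](OC(C)=O)[C@H]1C=O)[C@@H](C)CO[Si](c1ccccc1)(c1ccccc1)C(C)(C)C
F2 | step 18 | macrocyclic (2Z)-cyclodecene diol (9-OH, 4-OH, C6 ketone, C7=C19H2) | C=C1C[C@H](O)[C@@H]2[C@H](OC(C)=O)[C@H](C)C[C@@H]([C@@H](C)CO[Si](c3ccccc3)(c3ccccc3)C(C)(C)C)[C@@H]2/C=C(C)\[C@H](O)CC1=O
F3 | step 15 | 3-{[tert-butyl(dimethyl)silyl]oxymethyl}but-3-en-2-one | CC(=O)C(=C)CO[Si](C)(C)C(C)(C)C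
F4 | step 15 | silyl-protected aldol (25 with C8–OTBS in place of C8–Cl) | CC(C)(C)[Si](C)(C)OCC(=C)C(=O)C[C@@H](O)/C(C)=C\[C@H]1[C@@H](C[C@@H](C)[C@@H](OC(C)=O)[C@H]1COCc1ccc(OC)cc1)[C@@H](C)CO[Si](c1ccccc1)(c1ccccc1)C(C)(C)C
F5 | step 15 | C8 allylic alcohol (25 with C8–OH in place of C8–Cl) | OCC(=C)C(=O)C[C@@H](O)/C(C)=C\[C@H]1[C@@H](C[C@@H](C)[C@@H](OC(C)=O)[C@H]1COCc1ccc(OC)cc1)[C@@H](C)CO[Si](c1ccccc1)(c1ccccc1)C(C)(C)C
F6 | step 9 | (E)-enoyl oxazolidinone of 5's acid with (4R)-4-benzyloxazolidin-2-one | O=C(/C=C/[C@@H](C)CO[Si](c1ccccc1)(c1ccccc1)C(C)(C)C)N1C(=O)OC[C@H]1Cc1ccccc1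
F7 | step 9 | Diels–Alder adduct imide (15 with CHO replaced by the N-acyl oxazolidinone) | O=C([C@H]1[C@@H](CC(C)=C[C@H]1COCc1ccc(OC)cc1)[C@@H](C)CO[Si](c1ccccc1)(c1ccccc1)C(C)(C)C)N1C(=O)OC[C@H]1Cc1ccccc1
F8 | step 9 | primary alcohol (15 with CHO reduced to CH2OH) | OC[C@H]1[C@@H](CC(C)=C[C@H]1COCc1ccc(OC)cc1)[C@@H](C)CO[Si](c1ccccc1)(c1ccccc1)C(C)(C)C
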